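The route rests on disconnecting the two acetate C–O bonds together. In the ten-membered ring the acetoxy groups at C2 and C9 flank the Z-C1=C10 alkene on the same face, which is the signature of a 1,2-dioxine bridging C2 and C9. Step 16 therefore adds singlet oxygen across the ring diene C2=C1–C10=C9, forming both C–O bonds, the dioxine ring, the Z-alkene and the C2 and C9 stereocentres in one operation. Its precursor is the (1Z,4E,9Z)-triene that already holds the trans-fused methylene lactone (C6, C7) and the C8 angelate; it is built by a butenolide-directed indium allylation and a copper-mediated ring closure at C1–C10.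

Key step: step 16

Remark: ring positions carry germacrane numbers (C1–C15); the (S,S)-ProPhenol ligand is assumed to give the 4R carbinol in step 6, and its antipode is taken if the sense proves opposite.

Step 1
Reactants: 1 propargyl bromide; 2 ethynyltrimethylsilane
Product: 4 1-(trimethylsilyl)penta-1,4-diyne, via (trimethylsilyl)ethynylmagnesium bromide 3 (not isolated)
Conditions: 2, EtMgBr, THF, 0 °C to rt; CuCl (5 mol%), 1, 50 °C
Reagents that add atoms: none
Why: Copper-catalysed SN2 alkylation of the alkynyl Grignard reagent by the propargylic bromide should give the skipped diyne, and the silyl cap leaves a single terminal alkyne for step 2.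

Step 2
Reactants: 4 1-(trimethylsilyl)penta-1,4-diyne
Product: 7 (2E)-3-methyl-6-(trimethylsilyl)hex-2-en-5-yn-1-ol, via alkenylalane 5 (not isolated), via lithium alkenylalanate 6 (not isolated)
Conditions: AlMe3, Cp2ZrCl2 (25 mol%), CH2Cl2, 0 °C to rt; n-BuLi, THF, −78 °C; (CH2O)n, rt; 1 M HCl
Reagents that add atoms: trimethylaluminium C[Al](C)C; paraformaldehyde (as formaldehyde) C=O
Why: Negishi zirconium-catalysed carboalumination adds methyl and aluminium syn across the terminal alkyne with methyl on the internal carbon, and hydroxymethylation of the alanate with retention should fix the E-C4=C5 alkene with C15 and C6 in place while the silylalkyne stays inert.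

Step 3
Reactants: 7 (2E)-3-methyl-6-(trimethylsilyl)hex-2-en-5-yn-1-ol
Product: 8 (2E)-3-methyl-6-(tributylstannyl)hex-2-en-5-yn-1-ol
Conditions: (Bu3Sn)2O (1.2 equiv), Bu4NF (2 mol%), THF, 60 °C; aqueous work-up
Reagents that add atoms: bis(tributyltin) oxide CCCC[Sn](CCCC)(CCCC)O[Sn](CCCC)(CCCC)CCCC
Why: Fluoride-catalysed silicon-to-tin exchange at the alkyne terminus is driven by Si–O bond formation and should leave the alkene untouched, the hydroxyl being returned on work-up.

Step 4
Reactants: 8 (2E)-3-methyl-6-(tributylstannyl)hex-2-en-5-yn-1-ol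
Product: 10 (2E,5Z)-3-methyl-6-(tributylstannyl)hexa-2,5-dien-1-ol, via stannyl zirconocene alkene 9 (not isolated)
Conditions: Cp2Zr(H)Cl (2.2 equiv), THF, rt; then H2O
Reagents that add atoms: none
Why: Hydrozirconation of the stannylalkyne is syn and places zirconium on the tin-bearing carbon, so protonolysis of the C–Zr bond with retention should leave C3 and tin cis (Z-C1=C2), the trisubstituted alkene being too hindered to react.

Step 5
Reactants: 10 (2E,5Z)-3-methyl-6-(tributylstannyl)hexa-2,5-dien-1-ol
Product: 11 (2E,5Z)-3-methyl-6-(tributylstannyl)hexa-2,5-dienal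
Conditions: MnO2, CH2Cl2, rt
Reagents that add atoms: none
Why: Heterogeneous MnO2 oxidation is selective for the allylic alcohol and should spare the alkenylstannane and both alkene geometries.

Step 6
Reactants: 11 (2E,5Z)-3-methyl-6-(tributylstannyl)hexa-2,5-dienal; 12 methyl propiolate
Product: 14 methyl (4R,5E,8Z)-4-hydroxy-6-methyl-9-(tributylstannyl)nona-5,8-dien-2-ynoate, via zinc alkynylide 13 (not isolated)
Conditions: Me2Zn, (S,S)-ProPhenol (20 mol%), PhMe, 4 °C; aq NH4Cl
Reagents that add atoms: none
Why: Trost zinc–ProPhenol alkynylation delivers the zinc propiolate to one enantioface of the enal under catalyst control, which should set C6 as R in a substrate class (enals) for which the reaction is well established.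

Step 7
Reactants: 14 methyl (4R,5E,8Z)-4-hydroxy-6-methyl-9-(tributylstannyl)nona-5,8-dien-2-ynoate
Product: 15 methyl (4R,5E,8Z)-6-methyl-4-[(triethylsilyl)oxy]-9-(tributylstannyl)nona-5,8-dien-2-ynoate
Conditions: Et3SiCl, imidazole, CH2Cl2, 0 °C
Reagents that add atoms: chlorotriethylsilane CC[Si](Cl)(CC)CC
Why: Standard silylation masks the C6 hydroxyl so that the hydroalumination of step 8 is not diverted by an aluminium alkoxide.

Step 8
Reactants: 15 methyl (4R,5E,8Z)-6-methyl-4-[(triethylsilyl)oxy]-9-(tributylstannyl)nona-5,8-dien-2-ynoate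
Product: 17 methyl (2Z,4R,5E,8Z)-2-(hydroxymethyl)-6-methyl-4-[(triethylsilyl)oxy]-9-(tributylstannyl)nona-2,5,8-trienoate, via alumino acrylate 16 (not isolated)
Conditions: i-Bu2AlH, NMO, THF, 0 °C; then CH2O (from cracked (CH2O)n), 0 °C to rt; Rochelle salt
Reagents that add atoms: formaldehyde C=O
Why: Vinylalumination, in which the i-Bu2AlH–NMO complex adds hydride in conjugate fashion to the ynoate and the α-alumino acrylate is hydroxymethylated on the side of the new β-hydrogen, should place C6 cis to the ester and C13 on C11; any E isomer cannot lactonise in step 9 and is removed there.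

Step 9
Reactants: 17 methyl (2Z,4R,5E,8Z)-2-(hydroxymethyl)-6-methyl-4-[(triethylsilyl)oxy]-9-(tributylstannyl)nona-2,5,8-trienoate
Product: 19 (5R)-3-(hydroxymethyl)-5-[(1E,4Z)-2-methyl-5-(tributylstannyl)penta-1,4-dien-1-yl]furan-2(5H)-one, via hydroxy ester 18 (not isolated)
Conditions: PPTS (cat.), MeOH, rt
Reagents that add atoms: none
Why: Acid-catalysed methanolysis of the silyl ether frees the C6 hydroxyl, which sits cis to the ester and should close the butenolide by lactonisation without touching the C6 configuration.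

Step 10
Reactants: 19 (5R)-3-(hydroxymethyl)-5-[(1E,4Z)-2-methyl-5-(tributylstannyl)penta-1,4-dien-1-yl]furan-2(5H)-one
Product: 20 (5R)-3-(bromomethyl)-5-[(1E,4Z)-2-methyl-5-(tributylstannyl)penta-1,4-dien-1-yl]furan-2(5H)-one
Conditions: CBr4, PPh3, CH2Cl2, 0 °C
Reagents that add atoms: carbon tetrabromide BrC(Br)(Br)Br
Why: Appel bromination of the primary allylic alcohol runs under neutral conditions, chosen because amine bases would enolise the acidic C6–H of the butenolide.

Step 11
Reactants: 21 but-2-yn-1-ol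
Product: 23 (2Z)-3-iodobut-2-en-1-ol, via sodium oxaluminacycle 22 (not isolated)
Conditions: NaAlH2(OCH2CH2OMe)2, THF, 0 °C; then I2, −78 °C
Reagents that add atoms: iodine II
Why: Hydroxyl-directed trans-hydroalumination places aluminium on C3 cis to the carbinol carbon, and iodinolysis with retention should give the Z-iodoalkene that becomes C9=C10 with C14.

Step 12
Reactants: 23 (2Z)-3-iodobut-2-en-1-ol
Product: 24 (2Z)-3-iodobut-2-enal
Conditions: MnO2, CH2Cl2, rt, dark; used at once
Reagents that add atoms: none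
Why: Neutral allylic oxidation with MnO2 should give the enal without Z-to-E isomerisation if light and acid are excluded.

Step 13
Reactants: 20 (5R)-3-(bromomethyl)-5-[(1E,4Z)-2-methyl-5-(tributylstannyl)penta-1,4-dien-1-yl]furan-2(5H)-one; 24 (2Z)-3-iodobut-2-enal
Product: 26 (4R,5R)-4-[(1R,2Z)-1-hydroxy-3-iodobut-2-en-1-yl]-3-methylidene-5-[(1E,4Z)-2-methyl-5-(tributylstannyl)penta-1,4-dien-1-yl]oxolan-2-one, via allylindium bromide 25 (not isolated)
Conditions: In powder, THF/H2O (1:1), rt
Reagents that add atoms: none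
Why: In this Barbier allylation the allylindium adds through C7 in a closed six-membered transition state, so attack anti to the C6 substituent on the flat butenolide should set the trans-lactone, and because the ring holds C6 cis to the carbonyl (an E-crotyl-type reagent) the anti adduct with 8R should result while the exocyclic methylene forms in the same event.

Step 14
Reactants: 26 (4R,5R)-4-[(1R,2Z)-1-hydroxy-3-iodobut-2-en-1-yl]-3-methylidene-5-[(1E,4Z)-2-methyl-5-(tributylstannyl)penta-1,4-dien-1-yl]oxolan-2-one; 27 angelic acid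
Product: 29 (1R,2Z)-3-iodo-1-{(2R,3S)-4-methylidene-2-[(1E,4Z)-2-methyl-5-(tributylstannyl)penta-1,4-dien-1-yl]-5-oxooxolan-3-yl}but-2-en-1-yl (2Z)-2-methylbut-2-enoate, via angelic trichlorobenzoic anhydride 28 (not isolated)
Conditions: 27, 2,4,6-Cl3C6H2COCl, Et3N, PhMe, rt; then 26, PhMe, 75 °C
Reagents that add atoms: none
Why: Yamaguchi mixed-anhydride esterification without DMAP should acylate the hindered allylic alcohol while avoiding the nucleophile-catalysed Z-to-E isomerisation of the angeloyl group.

Step 15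
Reactants: 29 (1R,2Z)-3-iodo-1-{(2R,3S)-4-methylidene-2-[(1E,4Z)-2-methyl-5-(tributylstannyl)penta-1,4-dien-1-yl]-5-oxooxolan-3-yl}but-2-en-1-yl (2Z)-2-methylbut-2-enoate
Product: 31 (6R,7S,8S)-8-angeloyloxygermacra-1Z,4E,9Z,11(13)-tetraen-12,6-olide [(3aS,4S,5Z,7Z,10E,11aR)-6,10-dimethyl-3-methylidene-2-oxo-2,3,3a,4,9,11a-hexahydrocyclodeca[b]furan-4-yl (2Z)-2-methylbut-2-enoate], via alkenylcopper 30 (not isolated)
Conditions: CuTC (Cu thiophene-2-carboxylate, CuO2CC4H3S, 3 equiv), NMP, 0 °C to rt, 1 mM, slow addition of 29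
Reagents that add atoms: none
Why: Liebeskind copper-mediated Stille-type coupling exchanges tin for copper at the unhindered Z-alkenylstannane and joins it to the Z-alkenyl iodide (helped by the cis ester oxygen) with retention at both alkenes, which should close the ten-membered ring at C1–C10 without palladium, so that the allylic lactone and angelate cannot ionise, while high dilution holds back oligomers.

Step 16
Reactants: 31 (6R,7S,8S)-8-angeloyloxygermacra-1Z,4E,9Z,11(13)-tetraen-12,6-olide; 32 dioxygen
Product: 33 (2R,6R,7S,8R,9R)-8-angeloyloxy-2,9-epidioxygermacra-1(10)Z,4E,11(13)-trien-12,6-olide (C2,C9 endoperoxide)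
Conditions: O2, 5,10,15,20-tetraphenylporphyrin (1 mol%), hν (>500 nm), CH2Cl2, −40 °C
Reagents that add atoms: none
Why: Sensitised singlet oxygen adds to the cisoid conformer of the C2=C1–C10=C9 diene in a concerted suprafacial [4+2] cycloaddition that forms the C2–O and C9–O bonds and moves the π bond to C1=C10. The closest known reactions are the singlet-oxygen cycloadditions of cis,cis-cyclohepta- and cycloocta-1,3-diene to bicyclic 1,2-dioxines. The six-membered dioxine ring is closed by the cycloaddition itself, both oxygens bonding at once across the diene termini so that the peroxide bridges C2 and C9 of the carbocycle, which forces the new alkene to be Z and C3 and C8 to be cis on the dioxine. C9 is controlled by C8: 1,3-allylic strain against C1 holds H8 in the diene plane, ring carbon C7 and the chain behind it then cover one face, and oxygen should enter from the open face on which the C8–O bond lies, giving 9R, while C2 follows as 2R because both bonds form on the same face. The step needs this facial preference and cycloaddition ahead of the ene reaction at C4=C5 and at the C10 methyl; the conjugated diene is the most electron-rich π system, C4=C5 is deactivated by the allylic lactone oxygen at C6, the methylene lactone and angelate are electron-poor, and low temperature with a low-energy sensitiser spares the angelate geometry and the peroxide.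

Step 17
Reactants: 33 (2R,6R,7S,8R,9R)-8-angeloyloxy-2,9-epidioxygermacra-1(10)Z,4E,11(13)-trien-12,6-olide
Product: 34 (2R,6R,7S,8R,9R)-8-angeloyloxy-2,9-dihydroxygermacra-1(10)Z,4E,11(13)-trien-12,6-olide
Conditions: thiourea, MeOH/CH2Cl2, 0 °C to rt
Reagents that add atoms: none
Why: Thiourea reduces the O–O bond by nucleophilic attack on oxygen under neutral conditions, so both C–O bonds and hence 2R and 9R are kept in the cis-2-ene-1,4-diol and the enoates should not be reduced.

Step 18
Reactants: 34 (2R,6R,7S,8R,9R)-8-angeloyloxy-2,9-dihydroxygermacra-1(10)Z,4E,11(13)-trien-12,6-olide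
Product: 35 (2R,6R,7S,8R,9R)-2,9-diacetoxy-8-angeloyloxygermacra-1(10)Z,4E,11(13)-trien-12,6-olide [(3aS,4R,5R,6Z,8R,10E,11aR)-5,8-diacetoxy-6,10-dimethyl-3-methylidene-2-oxo-2,3,3a,4,5,8,9,11a-octahydrocyclodeca[b]furan-4-yl (2Z)-2-methylbut-2-enoate], the target
Conditions: Ac2O, pyridine, DMAP (cat.), CH2Cl2, 0 °C to rt, directly after step 17
Reagents that add atoms: acetic anhydride CC(=O)OC(C)=O
Why: DMAP-catalysed acetylation of both allylic hydroxyls, run at once so that the angeloyl group has no time to migrate from O8 to O9, should give the target without touching any stereocentre.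

Compound list
1 | propargyl bromide | C#CCBr | starting material
2 | ethynyltrimethylsilane | C#C[Si](C)(C)C | starting material
3 | (trimethylsilyl)ethynylmagnesium bromide | Br[Mg]C#C[Si](C)(C)C | intermediate
4 | 1-(trimethylsilyl)penta-1,4-diyne | C#CCC#C[Si](C)(C)C | intermediate
5 | dimethyl[(1E)-2-methyl-5-(trimethylsilyl)pent-1-en-4-yn-1-yl]alumane | C[Al](C)/C=C(\C)CC#C[Si](C)(C)C | intermediate
6 | lithium butyl(dimethyl)[(1E)-2-methyl-5-(trimethylsilyl)pent-1-en-4-yn-1-yl]aluminate | [Li+].CCCC[Al-](C)(C)/C=C(\C)CC#C[Si](C)(C)C | intermediate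
7 | (2E)-3-methyl-6-(trimethylsilyl)hex-2-en-5-yn-1-ol | OC/C=C(\C)CC#C[Si](C)(C)C | intermediate
8 | (2E)-3-methyl-6-(tributylstannyl)hex-2-en-5-yn-1-ol | OC/C=C(\C)CC#C[Sn](CCCC)(CCCC)CCCC | intermediate
9 | O-zirconated (2E,5Z)-6-[chlorobis(cyclopentadienyl)zirconio]-3-methyl-6-(tributylstannyl)hexa-2,5-dien-1-ol | Cl[Zr](OC/C=C(\C)C/C=C(\[Sn](CCCC)(CCCC)CCCC)[Zr](Cl)(C1C=CC=C1)C1C=CC=C1)(C1C=CC=C1)C1C=CC=C1 | intermediate
10 | (2E,5Z)-3-methyl-6-(tributylstannyl)hexa-2,5-dien-1-ol | OC/C=C(\C)C/C=C\[Sn](CCCC)(CCCC)CCCC | intermediate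
11 | (2E,5Z)-3-methyl-6-(tributylstannyl)hexa-2,5-dienal | O=C/C=C(\C)C/C=C\[Sn](CCCC)(CCCC)CCCC | intermediate
12 | methyl propiolate | C#CC(=O)OC | starting material
13 | methyl 3-(methylzincio)prop-2-ynoate | C[Zn]C#CC(=O)OC | intermediate
14 | methyl (4R,5E,8Z)-4-hydroxy-6-methyl-9-(tributylstannyl)nona-5,8-dien-2-ynoate | COC(=O)C#C[C@H](O)/C=C(\C)C/C=C\[Sn](CCCC)(CCCC)CCCC | intermediate
15 | methyl (4R,5E,8Z)-6-methyl-4-[(triethylsilyl)oxy]-9-(tributylstannyl)nona-5,8-dien-2-ynoate | COC(=O)C#C[C@H](O[Si](CC)(CC)CC)/C=C(\C)C/C=C\[Sn](CCCC)(CCCC)CCCC | intermediate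
16 | methyl (2E,4R,5E,8Z)-2-(diisobutylalumanyl)-6-methyl-4-[(triethylsilyl)oxy]-9-(tributylstannyl)nona-2,5,8-trienoate | COC(=O)/C(=C\[C@H](O[Si](CC)(CC)CC)/C=C(\C)C/C=C\[Sn](CCCC)(CCCC)CCCC)[Al](CC(C)C)CC(C)C | intermediate
17 | methyl (2Z,4R,5E,8Z)-2-(hydroxymethyl)-6-methyl-4-[(triethylsilyl)oxy]-9-(tributylstannyl)nona-2,5,8-trienoate | COC(=O)/C(CO)=C\[C@H](O[Si](CC)(CC)CC)/C=C(\C)C/C=C\[Sn](CCCC)(CCCC)CCCC | intermediate
18 | methyl (2Z,4R,5E,8Z)-4-hydroxy-2-(hydroxymethyl)-6-methyl-9-(tributylstannyl)nona-2,5,8-trienoate | COC(=O)/C(CO)=C\[C@H](O)/C=C(\C)C/C=C\[Sn](CCCC)(CCCC)CCCC | intermediate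
19 | (5R)-3-(hydroxymethyl)-5-[(1E,4Z)-2-methyl-5-(tributylstannyl)penta-1,4-dien-1-yl]furan-2(5H)-one | O=C1O[C@H](/C=C(\C)C/C=C\[Sn](CCCC)(CCCC)CCCC)C=C1CO | intermediate
20 | (5R)-3-(bromomethyl)-5-[(1E,4Z)-2-methyl-5-(tributylstannyl)penta-1,4-dien-1-yl]furan-2(5H)-one | O=C1O[C@H](/C=C(\C)C/C=C\[Sn](CCCC)(CCCC)CCCC)C=C1CBr | intermediate
21 | but-2-yn-1-ol | CC#CCO | starting material
22 | sodium 2,2-bis(2-methoxyethoxy)-3-methyl-2,5-dihydro-1,2-oxaluminol-2-uide | [Na+].COCCO[Al-]1(OCCOC)OCC=C1C | intermediate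
23 | (2Z)-3-iodobut-2-en-1-ol | OC/C=C(/C)I | intermediate
24 | (2Z)-3-iodobut-2-enal | O=C/C=C(/C)I | intermediate
25 | allylindium sesquibromide from 20, drawn as the allylindium dibromide | Br[In](Br)CC1=C[C@@H](/C=C(\C)C/C=C\[Sn](CCCC)(CCCC)CCCC)OC1=O | intermediate
26 | (4R,5R)-4-[(1R,2Z)-1-hydroxy-3-iodobut-2-en-1-yl]-3-methylidene-5-[(1E,4Z)-2-methyl-5-(tributylstannyl)penta-1,4-dien-1-yl]oxolan-2-one | C=C1C(=O)O[C@H](/C=C(\C)C/C=C\[Sn](CCCC)(CCCC)CCCC)[C@H]1[C@@H](O)/C=C(/C)I | intermediate
27 | angelic acid, (2Z)-2-methylbut-2-enoic acid | C/C=C(/C)C(=O)O | starting material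
28 | (2Z)-2-methylbut-2-enoic 2,4,6-trichlorobenzoic anhydride | C/C=C(/C)C(=O)OC(=O)c1c(Cl)cc(Cl)cc1Cl | intermediate
29 | (1R,2Z)-3-iodo-1-{(2R,3S)-4-methylidene-2-[(1E,4Z)-2-methyl-5-(tributylstannyl)penta-1,4-dien-1-yl]-5-oxooxolan-3-yl}but-2-en-1-yl (2Z)-2-methylbut-2-enoate | C=C1C(=O)O[C@H](/C=C(\C)C/C=C\[Sn](CCCC)(CCCC)CCCC)[C@H]1[C@@H](OC(=O)/C(C)=C\C)/C=C(/C)I | intermediate
30 | Z-alkenylcopper formed from 29 by tin-to-copper exchange at C1 | C=C1C(=O)O[C@H](/C=C(\C)C/C=C\[Cu])[C@H]1[C@@H](OC(=O)/C(C)=C\C)/C=C(/C)I | intermediate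
31 | (6R,7S,8S)-8-angeloyloxygermacra-1Z,4E,9Z,11(13)-tetraen-12,6-olide, the precursor of the key step | C=C1C(=O)O[C@@H]2/C=C(\C)C/C=C\C(C)=C/[C@H](OC(=O)/C(C)=C\C)[C@@H]12 | intermediate
32 | dioxygen | O=O | starting material
33 | (2R,6R,7S,8R,9R)-8-angeloyloxy-2,9-epidioxygermacra-1(10)Z,4E,11(13)-trien-12,6-olide | C=C1C(=O)O[C@@H]2/C=C(\C)C[C@@H](O3)/C=C(/C)[C@@H](O3)[C@H](OC(=O)/C(C)=C\C)[C@@H]12 | intermediate
34 | (2R,6R,7S,8R,9R)-8-angeloyloxy-2,9-dihydroxygermacra-1(10)Z,4E,11(13)-trien-12,6-olide | C=C1C(=O)O[C@@H]2/C=C(\C)C[C@@H](O)/C=C(/C)[C@@H](O)[C@H](OC(=O)/C(C)=C\C)[C@@H]12 | intermediate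
35 | (2R,6R,7S,8R,9R)-2,9-diacetoxy-8-angeloyloxygermacra-1(10)Z,4E,11(13)-trien-12,6-olide | C=C1C(=O)O[C@@H]2/C=C(\C)C[C@@H](OC(C)=O)/C=C(/C)[C@@H](OC(C)=O)[C@H](OC(=O)/C(C)=C\C)[C@@H]12 | target

Total step count: 18. Longest linear sequence: 16 steps (steps 1–10 and 13–18); steps 11 and 12 form the side branch.

Steps most likely to fail

1. Step 16. The twisted ten-membered diene may reach the cisoid geometry too rarely, so that singlet oxygen is used up by ene reaction at C4=C5 or at the C10 methyl, or it may add on the inner face. Fallback: the same dioxine is made without singlet oxygen, so that the ene pathway does not exist. Setting out from 31, ground-state oxygen is added under one-electron catalysis ((4-BrC6H4)3N·SbCl6, 5 mol%, O2, CH2Cl2, −78 °C, dark), a known radical-cation chain oxygenation of 1,3-dienes. The conjugated diene is the most easily oxidised π system of 31, and its radical cation should take up oxygen and close to the endoperoxide. The fallback comes back to the route at 33 and makes no compound outside the list (F0).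

2. Step 15. The ring may fail to close at C1–C10 because oligomerisation or protodestannylation outruns the coupling, or because the strained ring resists the C–C bond-forming event. Fallback: the ring is closed at C7–C8 instead. Setting out from 19 and 24:
- An intermolecular Stille coupling (Pd2(dba)3, AsPh3, NMP, rt) would give the trienal butenolide (5R)-3-(hydroxymethyl)-5-[(1E,4Z,6Z)-2,6-dimethyl-8-oxoocta-1,4,6-trien-1-yl]furan-2(5H)-one F1, kept cold and used at once.
- Appel bromination (CBr4, PPh3, CH2Cl2, 0 °C) would give the bromomethyl butenolide aldehyde F2.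
- An intramolecular indium Barbier allylation (In, THF/H2O, 1 mM) would close the ten-membered ring and form the methylene lactone together, through the same closed transition state as in step 13, to give the ring alcohol (6R,7R,8S)-8-hydroxygermacra-1Z,4E,9Z,11(13)-tetraen-12,6-olide F3.
- Esterification of F3 with the anhydride 28 as in step 14 comes back to the route at 31.

3. Step 13. The addition may leave the closed transition state and pass through an open one, which would erode or reverse the configuration at C8 while the trans-lactone is still set by the butenolide face. Fallback: C8 is then set by inversion instead of by the allylation. Setting out from 20 and 24, the coupling would deliver the C8 epimer (4R,5R)-4-[(1S,2Z)-1-hydroxy-3-iodobut-2-en-1-yl]-3-methylidene-5-[(1E,4Z)-2-methyl-5-(tributylstannyl)penta-1,4-dien-1-yl]oxolan-2-one F4. F4 would be esterified with angelic acid 27 under Mitsunobu conditions (PPh3, DIAD, PhMe, 0 °C), where the carboxylate displaces the activated hydroxyl with inversion and the Z-enoate is not isomerised. This comes back to the route at 29 and bypasses step 14.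

Further compounds
F0 | step 16 | none | none
F1 | step 15 | (5R)-3-(hydroxymethyl)-5-[(1E,4Z,6Z)-2,6-dimethyl-8-oxoocta-1,4,6-trien-1-yl]furan-2(5H)-one | O=C1O[C@H](/C=C(\C)C/C=C\C(C)=C/C=O)C=C1CO
F2 | step 15 | (5R)-3-(bromomethyl)-5-[(1E,4Z,6Z)-2,6-dimethyl-8-oxoocta-1,4,6-trien-1-yl]furan-2(5H)-one | O=C1O[C@H](/C=C(\C)C/C=C\C(C)=C/C=O)C=C1CBr
F3 | step 15 | (6R,7R,8S)-8-hydroxygermacra-1Z,4E,9Z,11(13)-tetraen-12,6-olide | C=C1C(=O)O[C@@H]2/C=C(\C)C/C=C\C(C)=C/[C@H](O)[C@@H]12
F4 | step 13 | (4R,5R)-4-[(1S,2Z)-1-hydroxy-3-iodobut-2-en-1-yl]-3-methylidene-5-[(1E,4Z)-2-methyl-5-(tributylstannyl)penta-1,4-dien-1-yl]oxolan-2-one | C=C1C(=O)O[C@H](/C=C(\C)C/C=C\[Sn](CCCC)(CCCC)CCCC)[C@H]1[C@H](O)/C=C(/C)I
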